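**Retrosynthetic overview**
1. Skeleton: all chain carbons and both guaiacyl rings are bought as one achiral piece, tetrahydrocurcumin 1. The route makes no C–C bond.
2. The O5 acetyl goes on first: 1 ⇒ (E)-enol acetate 2 by global O-acetylation. The symmetry of 1 allows only one enol acetate constitution.
3. Key C5–H disconnection: Re-face conjugate hydride transfer to C5 of 2 under a chiral Brønsted acid, through enol 3, gives (S)-triacetate 4.
4. Target 5 ⇐ 4 by chemoselective cleavage of the two aryl acetates.
5. Ring order: no ring is formed; both arenes come intact with 1.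

Assumption: C5 of the target is (S) as read from the SMILES (ketone at C3, acetoxy at C5). The (R)-acid is taken to deliver hydride to the Re face of C5 of 2; the (S)-acid is used instead if the first run shows the opposite sense.

**Step 1**
Reactants: 1 tetrahydrocurcumin, 1,7-bis(4-hydroxy-3-methoxyphenyl)heptane-3,5-dione
Product: 2 (E)-5-acetoxy-1,7-bis(4-acetoxy-3-methoxyphenyl)hept-4-en-3-one
Conditions: AcCl (3.3 equiv), Et3N (3.6 equiv), CH2Cl2, −20 → 0 °C, 2 h; cold aqueous NaHCO3 work-up
Reagents that add atoms: acetyl chloride, CC(Cl)=O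
Why: Base-mediated O-acylation, in which Et3N/AcCl esterifies both phenols and O-acetylates the open (non-chelated) triethylammonium enolate of the symmetric 1,3-diketone, gives a single enol acetate constitution with the E geometry expected from the W-shaped enolate; DMAP is left out to avoid O-to-C acyl migration, and no stereocentre is formed.

**Step 2**
Reactants: 2 (E)-5-acetoxy-1,7-bis(4-acetoxy-3-methoxyphenyl)hept-4-en-3-one
Product: 4 (S)-5-acetoxy-1,7-bis(4-acetoxy-3-methoxyphenyl)heptan-3-one, via (3Z,5S)-enol 3 (not isolated)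
Conditions: (R)-3,3′-bis(2,4,6-triisopropylphenyl)-1,1′-binaphthyl-2,2′-diyl N-triflylphosphoramide (5 mol %), diethyl 2,6-dimethyl-1,4-dihydropyridine-3,5-dicarboxylate (1.3 equiv), PhMe/CH2Cl2 4:1, 5 Å MS, 0 °C, dark, 24–48 h
Reagents that add atoms: none
Why: Proposed new method: asymmetric conjugate transfer hydrogenation of a β-acyloxy enone (vinylogous anhydride) by chiral Brønsted acid catalysis, in which the strongly acidic phosphoramide protonates the C3 carbonyl to a 1-acetoxy-3-hydroxyallyl cation held as a contact ion pair, the phosphoramidate also hydrogen-bonds the N–H of the Hantzsch ester, and hydride is passed inside this chiral pocket to the Re face of C5 to set (S) before enol 3 tautomerises to the ketone (C4 becomes CH2, so C5 is the only stereocentre); the closest known reaction types are chiral phosphoric acid-catalysed Hantzsch ester reduction of imines and counter-anion-directed iminium transfer hydrogenation of β,β-disubstituted enones, neither shown for β-acyloxy enones, and amine catalysts are avoided because 2 would acylate them.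

**Step 3**
Reactants: 4 (S)-5-acetoxy-1,7-bis(4-acetoxy-3-methoxyphenyl)heptan-3-one
Product: 5 (S)-5-acetoxy-1,7-bis(4-hydroxy-3-methoxyphenyl)heptan-3-one
Conditions: NH4OAc (10 equiv), MeOH/H2O 4:1, 20 °C, 6–12 h
Reagents that add atoms: none
Why: Chemoselective transesterification (methanolysis of aryl esters) works because phenoxide is a much better leaving group than a secondary alkoxide, so near-neutral NH4OAc in aqueous methanol cleaves only the two aryl acetates, and the C5 acetate, the ketone and the C5 stereocentre, which carries no acidic hydrogen, are left as they are.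

**Compound list**
1 | tetrahydrocurcumin, 1,7-bis(4-hydroxy-3-methoxyphenyl)heptane-3,5-dione | COc1cc(CCC(=O)CC(=O)CCc2ccc(O)c(OC)c2)ccc1O | starting material
2 | (E)-5-acetoxy-1,7-bis(4-acetoxy-3-methoxyphenyl)hept-4-en-3-one | COc1cc(CC/C(OC(C)=O)=C\C(=O)CCc2ccc(OC(C)=O)c(OC)c2)ccc1OC(C)=O | intermediate
3 | (3Z,5S)-5-acetoxy-1,7-bis(4-acetoxy-3-methoxyphenyl)hept-3-en-3-ol | COc1cc(CC/C(O)=C/[C@H](CCc2ccc(OC(C)=O)c(OC)c2)OC(C)=O)ccc1OC(C)=O | intermediate (not isolated)
4 | (S)-5-acetoxy-1,7-bis(4-acetoxy-3-methoxyphenyl)heptan-3-one | COc1cc(CCC(=O)C[C@H](CCc2ccc(OC(C)=O)c(OC)c2)OC(C)=O)ccc1OC(C)=O | intermediate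
5 | (S)-5-acetoxy-1,7-bis(4-hydroxy-3-methoxyphenyl)heptan-3-one | COc1cc(CCC(=O)C[C@H](CCc2ccc(O)c(OC)c2)OC(C)=O)ccc1O | target

**Totals**
Total step count: 3. Longest linear sequence: 3 steps (1 → 2 → 4 → 5).

**Steps most likely to fail**

Step 2 (the proposed new step). The risks are that acid activation alone is too weak for hydride transfer, that enol 3 loses acetic acid to the enone which is then over-reduced, and that acid-promoted E/Z leakage of 2 lowers the ee. The fallback uses known chemistry, sets out from 1 and comes back at 4. An (S)-selective ketoreductase picked from a screening panel (NADP+, i-PrOH as cosubstrate, KH2PO4/K2HPO4 buffer pH 7 with 10% DMSO, 30 °C) mono-reduces the symmetric diketone to (S)-5-hydroxy-1,7-bis(4-hydroxy-3-methoxyphenyl)heptan-3-one F1. Peracetylation of F1 with Ac2O in pyridine at 0 °C then gives 4.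

Step 1. The risks are an E/Z mixture, some C-acylation, and hydrolysis of the vinylogous anhydride on silica. The fallback sets out from 1 and comes back at 4. Acid-catalysed enol-ester exchange with isopropenyl acetate (cat. TsOH·H2O, 60 °C, acetone distilled off) acetylates both phenols and the hydrogen-bonded cis-enol to give (Z)-5-acetoxy-1,7-bis(4-acetoxy-3-methoxyphenyl)hept-4-en-3-one F2. F2 is reduced under the conditions of step 2, with the acid antipode chosen by the sense of the first run, through enol 3 to 4.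

Step 3. The risks are E1cB loss of the C5 acetate to the enone, or partial cleavage of the C5 acetate alongside the aryl esters. The fallback changes the phenol protecting group, sets out from 1 and comes back at 5.
- TBSCl and imidazole in DMF, with an aqueous citric acid wash to hydrolyse any enol silyl ether, give 1,7-bis[4-(tert-butyldimethylsilyloxy)-3-methoxyphenyl]heptane-3,5-dione F3.
- AcCl (1.1 equiv) and Et3N in CH2Cl2 at −20 °C give (E)-5-acetoxy-1,7-bis[4-(tert-butyldimethylsilyloxy)-3-methoxyphenyl]hept-4-en-3-one F4.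
- The conditions of step 2 reduce F4 through (3Z,5S)-5-acetoxy-1,7-bis[4-(tert-butyldimethylsilyloxy)-3-methoxyphenyl]hept-3-en-3-ol F5 (not isolated) to (S)-5-acetoxy-1,7-bis[4-(tert-butyldimethylsilyloxy)-3-methoxyphenyl]heptan-3-one F6.
- Et3N·3HF in THF at 20 °C removes both aryl silyl ethers under mildly acidic conditions to give 5.

**Further compounds**
F1 | step 2 | (S)-5-hydroxy-1,7-bis(4-hydroxy-3-methoxyphenyl)heptan-3-one | COc1cc(CCC(=O)C[C@H](CCc2ccc(O)c(OC)c2)O)ccc1O
F2 | step 1 | (Z)-5-acetoxy-1,7-bis(4-acetoxy-3-methoxyphenyl)hept-4-en-3-one | COc1cc(CC/C(OC(C)=O)=C/C(=O)CCc2ccc(OC(C)=O)c(OC)c2)ccc1OC(C)=O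
F3 | step 3 | 1,7-bis[4-(tert-butyldimethylsilyloxy)-3-methoxyphenyl]heptane-3,5-dione | COc1cc(CCC(=O)CC(=O)CCc2ccc(O[Si](C)(C)C(C)(C)C)c(OC)c2)ccc1O[Si](C)(C)C(C)(C)C
F4 | step 3 | (E)-5-acetoxy-1,7-bis[4-(tert-butyldimethylsilyloxy)-3-methoxyphenyl]hept-4-en-3-one | COc1cc(CC/C(OC(C)=O)=C\C(=O)CCc2ccc(O[Si](C)(C)C(C)(C)C)c(OC)c2)ccc1O[Si](C)(C)C(C)(C)C
F5 | step 3 | (3Z,5S)-5-acetoxy-1,7-bis[4-(tert-butyldimethylsilyloxy)-3-methoxyphenyl]hept-3-en-3-ol | COc1cc(CC/C(O)=C/[C@H](CCc2ccc(O[Si](C)(C)C(C)(C)C)c(OC)c2)OC(C)=O)ccc1O[Si](C)(C)C(C)(C)C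
F6 | step 3 | (S)-5-acetoxy-1,7-bis[4-(tert-butyldimethylsilyloxy)-3-methoxyphenyl]heptan-3-one | COc1cc(CCC(=O)C[C@H](CCc2ccc(O[Si](C)(C)C(C)(C)C)c(OC)c2)OC(C)=O)ccc1O[Si](C)(C)C(C)(C)C
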